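**Retrosynthetic overview**
- The palmitate is put on last, after the methoxymethyl (MOM) ether of the tetronate is removed. The bond from the ylidene CH (C1′) to the CH(CH3) stereocenter (C2′) comes from a stereoretentive Negishi coupling of an (S)-sec-alkylzinc with an (E)-5-(iodomethylidene) tetronate.
- The (S)-iodide comes from the (R)-alcohol by Appel inversion, and the alcohol from reductive desulfonylation of a hydroxy sulfone. That sulfone is assembled in one flask from methyl phenyl sulfone, (R)-propylene oxide and the (E,E)-allylic bromide.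
- Feature: C4′ is the middle CH2 of the three methylenes C3′–C5′ between the C2′ stereocenter and the C6′=C7′ alkene. Its neighbours are C3′ (an epoxide CH2) and C5′ (an allylic CH2), both natural electrophiles, so C4′ enters as a sulfonyl-stabilised nucleophile and the sulfone is then removed.
- The allylic bromide comes from geranyl acetate (SeO2 oxidation of the E-methyl) and 3-furylmethyl Grignard (copper-catalysed coupling at C1).
- Rings: the furan ring is bought; the butenolide ring is closed by 5-exo-dig iodolactonisation, which fixes the E-iodomethylidene, before the fragments are joined. The key step closes no ring.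

Key step: step 9

Remark: the target SMILES has the side chain trans to the ring oxygen, i.e. the (5E)-ylidene butenolide, with an (S) side-chain stereocenter. The route is built for this isomer, and the tetronate oxygen is carried as a MOM ether so it can be freed without nucleophiles that might equilibrate the congested E alkene.

Step 1
Reactants: 1 geranyl acetate [(2E)-3,7-dimethylocta-2,6-dien-1-yl acetate]
Product: 2 (2E,6E)-8-hydroxy-3,7-dimethylocta-2,6-dien-1-yl acetate
Conditions: SeO2 (cat.), t-BuOOH, salicylic acid (cat.), CH2Cl2, rt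
Reagents that add atoms: tert-butyl hydroperoxide, CC(C)(C)OO (its oxygen is handed on by the SeO2 catalyst, O=[Se]=O)
Why: Riley-type allylic oxidation (ene reaction then [2,3]-sigmatropic shift) should hydroxylate the (E)-methyl of the terminal trisubstituted alkene, the 2,3-alkene being deactivated by its allylic acetate.

Step 2
Reactants: 2 (2E,6E)-8-hydroxy-3,7-dimethylocta-2,6-dien-1-yl acetate
Product: 3 (2E,6E)-8-[(tert-butyldimethylsilyl)oxy]-3,7-dimethylocta-2,6-dien-1-yl acetate
Conditions: TBSCl, imidazole, DMF, rt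
Reagents that add atoms: tert-butyldimethylsilyl chloride, CC(C)(C)[Si](C)(C)Cl
Why: Standard silylation of a primary allylic alcohol masks the C8 oxygen so that the two chain ends can be handled separately.

Step 3
Reactants: 3 (2E,6E)-8-[(tert-butyldimethylsilyl)oxy]-3,7-dimethylocta-2,6-dien-1-yl acetate
Product: 4 (2E,6E)-8-[(tert-butyldimethylsilyl)oxy]-3,7-dimethylocta-2,6-dien-1-ol
Conditions: K2CO3, MeOH, rt
Reagents that add atoms: none
Why: Base-catalysed transesterification removes the acetate while the silyl ether is stable to carbonate in methanol.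

Step 4
Reactants: 4 (2E,6E)-8-[(tert-butyldimethylsilyl)oxy]-3,7-dimethylocta-2,6-dien-1-ol
Product: 5 {[(2E,6E)-8-bromo-2,6-dimethylocta-2,6-dien-1-yl]oxy}(tert-butyl)dimethylsilane
Conditions: CBr4, PPh3, CH2Cl2, 0 °C
Reagents that add atoms: carbon tetrabromide, BrC(Br)(Br)Br
Why: Appel bromination converts the primary allylic alcohol to the bromide under neutral conditions without allylic transposition or loss of the silyl ether.

Step 5
Reactants: 6 3-furanmethanol
Product: 8 3-(chloromethyl)furan, via furan-3-ylmethyl methanesulfonate 7 (not isolated)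
Conditions: MsCl, s-collidine, LiCl, DMF, 0 °C
Reagents that add atoms: lithium chloride, [Li+].[Cl-] (methanesulfonyl chloride, CS(=O)(=O)Cl, only puts the mesyl group on intermediate 7)
Why: In situ mesylation and chloride displacement under buffered conditions gives the acid-sensitive furylmethyl chloride without exposing the furan to strong acid.

Step 6
Reactants: 8 3-(chloromethyl)furan; 5 {[(2E,6E)-8-bromo-2,6-dimethylocta-2,6-dien-1-yl]oxy}(tert-butyl)dimethylsilane
Product: 10 tert-butyl{[(2E,6E)-9-(furan-3-yl)-2,6-dimethylnona-2,6-dien-1-yl]oxy}dimethylsilane, via furan-3-ylmethylmagnesium chloride 9 (not isolated)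
Conditions: Mg, THF, 0 °C → rt; then 5, Li2CuCl4 (cat.), THF, 0 °C
Reagents that add atoms: none
Why: Copper-catalysed cross-coupling of the benzylic-type Grignard reagent with the primary allylic bromide should proceed by direct SN2 substitution at CH2 with retention of the E alkene, copper also suppressing reaction through the furan 2-position.

Step 7
Reactants: 10 tert-butyl{[(2E,6E)-9-(furan-3-yl)-2,6-dimethylnona-2,6-dien-1-yl]oxy}dimethylsilane
Product: 11 (2E,6E)-9-(furan-3-yl)-2,6-dimethylnona-2,6-dien-1-ol
Conditions: TBAF, THF, rt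
Reagents that add atoms: none
Why: Fluoride-induced desilylation frees the allylic alcohol without touching the furan or the alkenes.

Step 8
Reactants: 11 (2E,6E)-9-(furan-3-yl)-2,6-dimethylnona-2,6-dien-1-ol
Product: 12 3-[(3E,7E)-9-bromo-4,8-dimethylnona-3,7-dien-1-yl]furan
Conditions: CBr4, PPh3, CH2Cl2, −20 → 0 °C; used directly
Reagents that add atoms: carbon tetrabromide, BrC(Br)(Br)Br
Why: Appel bromination under neutral conditions gives the primary (E)-allylic bromide without acid that would damage the furan.

Step 9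
Reactants: 13 methyl phenyl sulfone; 14 (R)-propylene oxide; 12 3-[(3E,7E)-9-bromo-4,8-dimethylnona-3,7-dien-1-yl]furan
Product: 18 (2R,6E,10E)-13-(furan-3-yl)-6,10-dimethyl-4-(phenylsulfonyl)trideca-6,10-dien-2-ol (both epimers at C4), via lithiomethyl phenyl sulfone 15 (not isolated), via lithium alkoxide of (R)-4-(phenylsulfonyl)butan-2-ol 16 (not isolated), via C,O-dilithio derivative of (R)-4-(phenylsulfonyl)butan-2-ol 17 (not isolated)
Conditions: n-BuLi (1.0 equiv), THF–DMPU, −78 °C; 14, −78 °C → rt; recool to −78 °C, n-BuLi (1.05 equiv); 12 (limiting), −78 → −20 °C; H2O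
Reagents that add atoms: none
Why: n-BuLi deprotonates methyl phenyl sulfone and the soft sulfonyl carbanion opens (R)-propylene oxide by SN2 attack at the unsubstituted CH2, so no bond to the carbinol carbon is touched and its (R) configuration is that of the epoxide; a second equivalent of n-BuLi then gives the alkoxide/α-sulfonyl dianion, whose carbon displaces bromide from the primary allylic carbon of 12 by SN2. The closest known reaction type is the sequential epoxide opening and C-alkylation of α-sulfonyl carbanions, here run in one flask. No ring is closed. The only new stereocenter is the sulfonyl carbon, which forms without control and is deleted in step 10. The step needs CH2-selective epoxide opening, C- over O-alkylation, and SN2 over SN2′ attack with both E alkenes kept; the unhindered epoxide CH2, the far higher nucleophilicity of the carbanion than of the lithium alkoxide at −78 °C, and the primary, unhindered allylic carbon of 12 should secure these. Keeping 12 as the limiting component prevents leftover lithiated sulfone from wasting it.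

Step 10
Reactants: 18 (2R,6E,10E)-13-(furan-3-yl)-6,10-dimethyl-4-(phenylsulfonyl)trideca-6,10-dien-2-ol
Product: 19 (2R,6E,10E)-13-(furan-3-yl)-6,10-dimethyltrideca-6,10-dien-2-ol
Conditions: Na(Hg) (6% Na), Na2HPO4, MeOH–THF, −20 °C → rt
Reagents that add atoms: none
Why: Single-electron reductive cleavage of the alkyl–sulfonyl bond removes the sulfone and its uncontrolled stereocenter; the sulfonyl carbon is not allylic, so no alkene migration is expected, and the γ-hydroxyl cannot undergo Julia-type elimination.

Step 11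
Reactants: 19 (2R,6E,10E)-13-(furan-3-yl)-6,10-dimethyltrideca-6,10-dien-2-ol
Product: 20 3-[(3E,7E,12S)-12-iodo-4,8-dimethyltrideca-3,7-dien-1-yl]furan
Conditions: PPh3, I2, N-methylimidazole, CH2Cl2, −10 °C
Reagents that add atoms: iodine, II
Why: Appel iodination displaces the alkoxyphosphonium group by iodide with SN2 inversion, turning the (R)-carbinol into the (S)-iodide, and the low temperature limits iodide–iodide exchange that would erode the configuration.

Step 12
Reactants: 21 methyl propionate
Product: 23 methyl (2E)-3-(methoxymethoxy)-2-methylprop-2-enoate, via sodium enolate of methyl 2-formylpropanoate 22 (not isolated)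
Conditions: NaH, HCO2Me, THF (cat. MeOH), 0 °C → rt; then MOMCl, DMF, 0 °C
Reagents that add atoms: methyl formate, COC=O; chloromethyl methyl ether, COCCl
Why: Crossed Claisen formylation gives the sodium formyl-enolate, which the hard electrophile MOMCl alkylates on oxygen to give mainly the (E)-enol ether with the alkoxy group anti to the ester.

Step 13
Reactants: 23 methyl (2E)-3-(methoxymethoxy)-2-methylprop-2-enoate
Product: 26 methyl (2E)-3-(methoxymethoxy)-2-methyl-5-(trimethylsilyl)pent-2-en-4-ynoate, via methyl (2E)-3-lithio-3-(methoxymethoxy)-2-methylprop-2-enoate 24 (not isolated), via [(1Z)-3-methoxy-1-(methoxymethoxy)-2-methyl-3-oxoprop-1-en-1-yl]zinc chloride 25 (not isolated)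
Conditions: LDA, THF, −95 °C; ZnCl2, −95 → 0 °C; BrC≡CSiMe3, Pd(PPh3)4 (cat.), 0 °C → rt
Reagents that add atoms: (bromoethynyl)trimethylsilane, C[Si](C)(C)C#CBr
Why: Carbonyl-directed β-lithiation of a β-alkoxyacrylate gives the chelated alkenyllithium with the metal cis to the ester, and transmetalation to zinc followed by Negishi alkenyl–alkynyl coupling with retention places the alkyne cis to the ester as the later lactonisation requires.

Step 14
Reactants: 26 methyl (2E)-3-(methoxymethoxy)-2-methyl-5-(trimethylsilyl)pent-2-en-4-ynoate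
Product: 28 (5E)-5-(iodomethylidene)-4-(methoxymethoxy)-3-methylfuran-2(5H)-one, via lithium (2E)-3-(methoxymethoxy)-2-methylpent-2-en-4-ynoate 27 (not isolated)
Conditions: LiOH, THF–H2O, rt → 40 °C; concentrate; I2, NaHCO3, MeCN–H2O, 0 °C, dark; Na2S2O3 work-up
Reagents that add atoms: lithium hydroxide, [Li+].[OH-] (carboxylate oxygen); iodine, II
Why: Saponification with C-desilylation gives the carboxylate, and iodolactonisation of the terminal alkyne should then close the butenolide by 5-exo-dig anti addition of oxygen and iodine at the internal alkyne carbon, which places iodine trans to the ring oxygen (E).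

Step 15
Reactants: 20 3-[(3E,7E,12S)-12-iodo-4,8-dimethyltrideca-3,7-dien-1-yl]furan; 28 (5E)-5-(iodomethylidene)-4-(methoxymethoxy)-3-methylfuran-2(5H)-one
Product: 31 (5E)-5-[(2S,6E,10E)-13-(furan-3-yl)-2,6,10-trimethyltrideca-6,10-dien-1-ylidene]-4-(methoxymethoxy)-3-methylfuran-2(5H)-one, via (S)-sec-alkyllithium 29 (not isolated), via (S)-sec-alkyl(trimethylsilylmethyl)zinc 30 (not isolated)
Conditions: t-BuLi (2.2 equiv), pentane–Et2O (3:2), −100 °C, inverse addition; Me3SiCH2ZnBr·LiBr (Et2O), −100 → −25 °C; then 28, Pd2I2(PtBu3)2 (cat.), toluene, −25 °C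
Reagents that add atoms: none
Why: Iodine–lithium exchange at −100 °C in a hydrocarbon-rich medium and transmetalation to zinc both proceed with retention, the mixed dialkylzinc is configurationally stable, and the palladium-catalysed Negishi coupling with the alkenyl iodide retains both the sp3 configuration (S) and the E geometry of the former C–I bond, the brief exposure at −100 °C sparing the furan C–H bonds.

Step 16
Reactants: 31 (5E)-5-[(2S,6E,10E)-13-(furan-3-yl)-2,6,10-trimethyltrideca-6,10-dien-1-ylidene]-4-(methoxymethoxy)-3-methylfuran-2(5H)-one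
Product: 32 (5E)-5-[(2S,6E,10E)-13-(furan-3-yl)-2,6,10-trimethyltrideca-6,10-dien-1-ylidene]-4-hydroxy-3-methylfuran-2(5H)-one
Conditions: HCl (0.1 M) in MeOH–THF, 0 °C → rt
Reagents that add atoms: none
Why: The MOM ether of a vinylogous acid is an acylal-like acetal that should cleave by mild acid-catalysed transacetalisation to methanol, under conditions too weak to protonate the furan, the alkenes or the ylidene.

Step 17
Reactants: 32 (5E)-5-[(2S,6E,10E)-13-(furan-3-yl)-2,6,10-trimethyltrideca-6,10-dien-1-ylidene]-4-hydroxy-3-methylfuran-2(5H)-one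
Product: 33 (2E)-2-[(2S,6E,10E)-13-(furan-3-yl)-2,6,10-trimethyltrideca-6,10-dien-1-ylidene]-4-methyl-5-oxo-2,5-dihydrofuran-3-yl hexadecanoate (CNP0269639.1)
Conditions: palmitoyl chloride, Et3N, CH2Cl2, −20 → 0 °C
Reagents that add atoms: palmitoyl chloride, CCCCCCCCCCCCCCCC(=O)Cl
Why: The triethylammonium tetronate is acylated on the C4 oxygen because C3 is blocked by its methyl group and the 4-acyloxybutenolide is the conjugated, more stable O-acyl isomer.

**Compound list**
1 | geranyl acetate | CC(C)=CCC/C(C)=C/COC(C)=O | starting material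
2 | (2E,6E)-8-hydroxy-3,7-dimethylocta-2,6-dien-1-yl acetate | OC/C(C)=C/CC/C(C)=C/COC(C)=O | intermediate
3 | (2E,6E)-8-[(tert-butyldimethylsilyl)oxy]-3,7-dimethylocta-2,6-dien-1-yl acetate | CC(C)(C)[Si](C)(C)OC/C(C)=C/CC/C(C)=C/COC(C)=O | intermediate
4 | (2E,6E)-8-[(tert-butyldimethylsilyl)oxy]-3,7-dimethylocta-2,6-dien-1-ol | CC(C)(C)[Si](C)(C)OC/C(C)=C/CC/C(C)=C/CO | intermediate
5 | {[(2E,6E)-8-bromo-2,6-dimethylocta-2,6-dien-1-yl]oxy}(tert-butyl)dimethylsilane | CC(C)(C)[Si](C)(C)OC/C(C)=C/CC/C(C)=C/CBr | intermediate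
6 | 3-furanmethanol | OCc1ccoc1 | starting material
7 | furan-3-ylmethyl methanesulfonate | CS(=O)(=O)OCc1ccoc1 | intermediate
8 | 3-(chloromethyl)furan | ClCc1ccoc1 | intermediate
9 | furan-3-ylmethylmagnesium chloride | Cl[Mg]Cc1ccoc1 | intermediate
10 | tert-butyl{[(2E,6E)-9-(furan-3-yl)-2,6-dimethylnona-2,6-dien-1-yl]oxy}dimethylsilane | CC(C)(C)[Si](C)(C)OC/C(C)=C/CC/C(C)=C/CCc1ccoc1 | intermediate
11 | (2E,6E)-9-(furan-3-yl)-2,6-dimethylnona-2,6-dien-1-ol | OC/C(C)=C/CC/C(C)=C/CCc1ccoc1 | intermediate
12 | 3-[(3E,7E)-9-bromo-4,8-dimethylnona-3,7-dien-1-yl]furan | BrC/C(C)=C/CC/C(C)=C/CCc1ccoc1 | intermediate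
13 | methyl phenyl sulfone | CS(=O)(=O)c1ccccc1 | starting material
14 | (R)-propylene oxide | C[C@@H]1CO1 | starting material
15 | lithiomethyl phenyl sulfone | [Li]CS(=O)(=O)c1ccccc1 | intermediate
16 | lithium alkoxide of (R)-4-(phenylsulfonyl)butan-2-ol | C[C@@H](O[Li])CCS(=O)(=O)c1ccccc1 | intermediate
17 | C,O-dilithio derivative of (R)-4-(phenylsulfonyl)butan-2-ol | C[C@@H](O[Li])CC([Li])S(=O)(=O)c1ccccc1 | intermediate
18 | (2R,6E,10E)-13-(furan-3-yl)-6,10-dimethyl-4-(phenylsulfonyl)trideca-6,10-dien-2-ol, both C4 epimers | C[C@@H](O)CC(C/C(C)=C/CC/C(C)=C/CCc1ccoc1)S(=O)(=O)c1ccccc1 | intermediate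
19 | (2R,6E,10E)-13-(furan-3-yl)-6,10-dimethyltrideca-6,10-dien-2-ol | C[C@@H](O)CCC/C(C)=C/CC/C(C)=C/CCc1ccoc1 | intermediate
20 | 3-[(3E,7E,12S)-12-iodo-4,8-dimethyltrideca-3,7-dien-1-yl]furan | C[C@H](I)CCC/C(C)=C/CC/C(C)=C/CCc1ccoc1 | intermediate
21 | methyl propionate | CCC(=O)OC | starting material
22 | sodium enolate of methyl 2-formylpropanoate | [Na+].[O-]C=C(C)C(=O)OC | intermediate
23 | methyl (2E)-3-(methoxymethoxy)-2-methylprop-2-enoate | COCO/C=C(\C)C(=O)OC | intermediate
24 | methyl (2E)-3-lithio-3-(methoxymethoxy)-2-methylprop-2-enoate | COCO/C([Li])=C(\C)C(=O)OC | intermediate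
25 | [(1Z)-3-methoxy-1-(methoxymethoxy)-2-methyl-3-oxoprop-1-en-1-yl]zinc chloride | COCO/C([Zn]Cl)=C(\C)C(=O)OC | intermediate
26 | methyl (2E)-3-(methoxymethoxy)-2-methyl-5-(trimethylsilyl)pent-2-en-4-ynoate | COCO/C(C#C[Si](C)(C)C)=C(\C)C(=O)OC | intermediate
27 | lithium (2E)-3-(methoxymethoxy)-2-methylpent-2-en-4-ynoate | COCO/C(C#C)=C(\C)C(=O)[O-].[Li+] | intermediate
28 | (5E)-5-(iodomethylidene)-4-(methoxymethoxy)-3-methylfuran-2(5H)-one | COCOC1=C(C)C(=O)O/C1=C/I | intermediate
29 | [(2S,6E,10E)-13-(furan-3-yl)-6,10-dimethyltrideca-6,10-dien-2-yl]lithium | C[C@H]([Li])CCC/C(C)=C/CC/C(C)=C/CCc1ccoc1 | intermediate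
30 | [(2S,6E,10E)-13-(furan-3-yl)-6,10-dimethyltrideca-6,10-dien-2-yl][(trimethylsilyl)methyl]zinc | C[C@H]([Zn]C[Si](C)(C)C)CCC/C(C)=C/CC/C(C)=C/CCc1ccoc1 | intermediate
31 | (5E)-5-[(2S,6E,10E)-13-(furan-3-yl)-2,6,10-trimethyltrideca-6,10-dien-1-ylidene]-4-(methoxymethoxy)-3-methylfuran-2(5H)-one | COCOC1=C(C)C(=O)O/C1=C/[C@@H](C)CCC/C(C)=C/CC/C(C)=C/CCc1ccoc1 | intermediate
32 | (5E)-5-[(2S,6E,10E)-13-(furan-3-yl)-2,6,10-trimethyltrideca-6,10-dien-1-ylidene]-4-hydroxy-3-methylfuran-2(5H)-one | OC1=C(C)C(=O)O/C1=C/[C@@H](C)CCC/C(C)=C/CC/C(C)=C/CCc1ccoc1 | intermediate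
33 | (2E)-2-[(2S,6E,10E)-13-(furan-3-yl)-2,6,10-trimethyltrideca-6,10-dien-1-ylidene]-4-methyl-5-oxo-2,5-dihydrofuran-3-yl hexadecanoate | CCCCCCCCCCCCCCCC(=O)OC1=C(C)C(=O)O/C1=C/[C@@H](C)CCC/C(C)=C/CC/C(C)=C/CCc1ccoc1 | target

**Totals**
Total step count: 17.
Longest linear sequence: 13 steps (1, 2, 3, 4, 6, 7, 8, 9, 10, 11, 15, 16, 17 from geranyl acetate).

**Steps most likely to fail**

Step 15. The configuration may erode during iodine–lithium exchange or transmetalation, the organolithium may abstract a furan proton, or palladium may undergo β-hydride elimination at the hindered alkenyl position cis to the MOM ether. The fallback makes the same bond by a stereoretentive Stille coupling of a tin nucleophile installed by SN2 inversion. It sets out from alcohol 19 and skips iodide 20. Alcohol 19 is mesylated (MsCl, Et3N, CH2Cl2, 0 °C) to (2R,6E,10E)-13-(furan-3-yl)-6,10-dimethyltrideca-6,10-dien-2-yl methanesulfonate F1. The mesylate is displaced with inversion by the lithium stannatranide made from 1-chloro-5-aza-1-stannabicyclo[3.3.3]undecane and lithium naphthalenide (THF, −78 °C → rt), giving 1-[(2S,6E,10E)-13-(furan-3-yl)-6,10-dimethyltrideca-6,10-dien-2-yl]-5-aza-1-stannabicyclo[3.3.3]undecane F2. F2 is coupled with 28 (Pd(dba)2, JackiePhos, CuCl, KF, MeCN, 60 °C) with retention at carbon, and the sequence comes back to the route at 31.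

Step 14. The carboxylate may close in the 6-endo mode to an iodopyranone, or iodine may attack the enol-ether carbon instead of the alkyne. The fallback replaces the iodonium pathway by oxymercuration, which is strictly Markovnikov and anti, followed by iododemercuration with retention. It sets out from carboxylate 27, made from 26 as in step 14. Treatment with Hg(OAc)2 (CH2Cl2–H2O, rt) and then aqueous NaCl gives chloro{(E)-[3-(methoxymethoxy)-4-methyl-5-oxofuran-2(5H)-ylidene]methyl}mercury F3. I2 in CH2Cl2 at 0 °C then converts F3 to 28, where the route resumes.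

Step 13. Halogen–zinc exchange between the alkenylzinc and the bromoalkyne may lead to homocoupling, or the lithio species may decompose before transmetalation. The fallback reverses the coupling polarity. It sets out from the lithio species 24, which is quenched with I2 at −95 °C to give methyl (2Z)-3-iodo-3-(methoxymethoxy)-2-methylprop-2-enoate F4. Sonogashira coupling of F4 with ethynyltrimethylsilane (PdCl2(PPh3)2, CuI, Et3N, THF, rt) retains the alkene geometry and comes back to the route at 26.

Further compounds
F1 | step 15 | (2R,6E,10E)-13-(furan-3-yl)-6,10-dimethyltrideca-6,10-dien-2-yl methanesulfonate | C[C@@H](OS(C)(=O)=O)CCC/C(C)=C/CC/C(C)=C/CCc1ccoc1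
F2 | step 15 | 1-[(2S,6E,10E)-13-(furan-3-yl)-6,10-dimethyltrideca-6,10-dien-2-yl]-5-aza-1-stannabicyclo[3.3.3]undecane | C[C@H]([Sn]12CCCN(CCC1)CCC2)CCC/C(C)=C/CC/C(C)=C/CCc1ccoc1
F3 | step 14 | chloro{(E)-[3-(methoxymethoxy)-4-methyl-5-oxofuran-2(5H)-ylidene]methyl}mercury | COCOC1=C(C)C(=O)O/C1=C/[Hg]Cl
F4 | step 13 | methyl (2Z)-3-iodo-3-(methoxymethoxy)-2-methylprop-2-enoate | COCO/C(I)=C(\C)C(=O)OC
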